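**Retrosynthetic overview**
- Target 17 ⇐ tetra-MOM flavanone 16 ⇐ spiro-dithiane 15, in which C4 is still masked.
- 15 ⇐ one-flask annulation. The 2-lithio-1,3-dithiane of the A ring (an acyl anion) attacks the CH2 of (R)-aryloxirane 12 to make C3–C4. The alkoxide so formed then displaces an ortho fluoride to make O1–C8a.
- The epoxide oxygen becomes O1 and the benzylic C–O bond is never broken, so C2 comes from the epoxide with retention.
- A-ring dithiane 8 ⇐ 5-fluororesorcinol by two directed metalations (geranyl between the two OMOM groups, dithianyl next to F). Epoxide 12 ⇐ 3,5-dihydroxybenzaldehyde by methylene transfer and hydrolytic kinetic resolution.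
- Both benzene rings are bought; the pyranone ring is the only ring built, in step 7.

Assumption: 5-fluororesorcinol is bought as a catalogue compound; geranyl = (2E)-3,7-dimethylocta-2,6-dien-1-yl and MOM = methoxymethyl throughout.

**Step 1**
Reactants: 1 5-fluororesorcinol
Product: 2 1-fluoro-3,5-bis(methoxymethoxy)benzene
Conditions: NaH, MOMCl, THF/DMF, 0 °C → rt
Reagents that add atoms: chloromethyl methyl ether (MOMCl), COCCl
Why: Williamson-type O-alkylation of the bis-phenoxide; MOM directs ortho-lithiation, survives the organometallic and basic steps, and leaves under mild acid at the end.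

**Step 2**
Reactants: 2 1-fluoro-3,5-bis(methoxymethoxy)benzene; 3 geranyl bromide
Product: 5 5-fluoro-2-geranyl-1,3-bis(methoxymethoxy)benzene, via aryllithium 4 (not isolated)
Conditions: n-BuLi, Et2O, 0 °C; CuI (10 mol%), 3, −30 °C → rt
Reagents that add atoms: none
Why: Directed ortho-metalation with n-BuLi alone is coordination-controlled, so lithiation is expected at the carbon flanked by both chelating OMOM groups rather than next to F; copper-catalysed SN2 allylation then keeps the E olefin.

**Step 3**
Reactants: 5 5-fluoro-2-geranyl-1,3-bis(methoxymethoxy)benzene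
Product: 8 2-[6-fluoro-3-geranyl-2,4-bis(methoxymethoxy)phenyl]-1,3-dithiane, via aryllithium 6 (not isolated), via arylmagnesium bromide 7 (not isolated)
Conditions: n-BuLi, THF, −78 °C; MgBr2·OEt2, −78 °C; 2-chloro-1,3-dithiane (from 1,3-dithiane, NCS, PhMe, rt), −78 → 0 °C
Reagents that add atoms: 2-chloro-1,3-dithiane, ClC1SCCCS1 (made just before use from 1,3-dithiane, C1CSCSC1, and N-chlorosuccinimide, O=C1CCC(=O)N1Cl)
Why: Second directed ortho-metalation at the only ring C–H type left (between F and OMOM, the most acidic), Mg transmetalation to tame the o-fluoroaryl anion, then electrophilic dithianylation of the Grignard reagent with 2-chloro-1,3-dithiane installs the masked acyl carbon without any acid near the MOM groups.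

**Step 4**
Reactants: 9 3,5-dihydroxybenzaldehyde
Product: 10 3,5-bis(methoxymethoxy)benzaldehyde
Conditions: NaH, MOMCl, THF/DMF, 0 °C → rt
Reagents that add atoms: chloromethyl methyl ether (MOMCl), COCCl
Why: Williamson-type MOM protection of both phenols; the aldehyde is non-enolisable and untouched.

**Step 5**
Reactants: 10 3,5-bis(methoxymethoxy)benzaldehyde
Product: 11 rac-2-[3,5-bis(methoxymethoxy)phenyl]oxirane
Conditions: Me3S+ I−, NaH, DMSO/THF, 0 °C → rt
Reagents that add atoms: trimethylsulfonium iodide, C[S+](C)C.[I-]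
Why: Corey–Chaykovsky methylene transfer from the sulfonium ylide to a non-enolisable aryl aldehyde gives the terminal epoxide directly.

**Step 6**
Reactants: 11 rac-2-[3,5-bis(methoxymethoxy)phenyl]oxirane
Product: 12 (2R)-2-[3,5-bis(methoxymethoxy)phenyl]oxirane
Conditions: (R,R)-(salen)Co(III)OAc (1 mol%), H2O (0.55 equiv), THF, 0 °C → rt
Reagents that add atoms: none
Why: Jacobsen hydrolytic kinetic resolution; the catalyst enantiomer that hydrolyses the (S)-epoxide is used, so the (R)-epoxide is recovered in high ee (at most 50% yield), and this sets the only stereocentre of the target.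

**Step 7**
Reactants: 8 2-[6-fluoro-3-geranyl-2,4-bis(methoxymethoxy)phenyl]-1,3-dithiane; 12 (2R)-2-[3,5-bis(methoxymethoxy)phenyl]oxirane
Product: 15 (2S)-2-[3,5-bis(methoxymethoxy)phenyl]-6-geranyl-5,7-bis(methoxymethoxy)spiro[chromane-4,2'-[1,3]dithiane], via lithiated dithiane 13 (not isolated), via alkoxide 14 (not isolated)
Conditions: LDA, THF, −40 °C; 12, −40 °C → rt; then KOt-Bu, DMPU, 60 °C
Reagents that add atoms: none
Why: Proposed new method: the 2-lithio-2-aryl-1,3-dithiane (acyl-anion equivalent; LDA under amine-equilibrating conditions selects the S,S-benzylic C–H over the F/OMOM-flanked ring C–H that n-BuLi would attack) opens the epoxide at its CH2 (Corey–Seebach reaction, C3–C4 bond, benzylic C–O untouched so the (R)-epoxide geometry is retained and reads (S) by CIP), and after Li→K exchange the tethered alkoxide displaces the ortho fluoride in a six-membered intramolecular SNAr helped inductively by the two meta OMOM groups and the gem-disubstituted C4, the closest known reaction type being base-mediated SNAr cyclisation of 3-(2-fluoroaryl)propan-1-ols to chromans and flavans; because the ketone is masked, no retro-oxa-Michael can erode C2.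

**Step 8**
Reactants: 15 (2S)-2-[3,5-bis(methoxymethoxy)phenyl]-6-geranyl-5,7-bis(methoxymethoxy)spiro[chromane-4,2'-[1,3]dithiane]
Product: 16 (2S)-2-[3,5-bis(methoxymethoxy)phenyl]-6-geranyl-5,7-bis(methoxymethoxy)chroman-4-one
Conditions: MeI, CaCO3, MeCN/H2O (9:1), 45 °C
Reagents that add atoms: water, O
Why: Alkylative dethioacetalisation (S-methylation, aryl-stabilised thionium, hydrolysis) is non-oxidative and buffered, so the geranyl olefins, the electron-rich arene and the MOM acetals survive and the ketone never meets base that could open the ring at C2.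

**Step 9**
Reactants: 16 (2S)-2-[3,5-bis(methoxymethoxy)phenyl]-6-geranyl-5,7-bis(methoxymethoxy)chroman-4-one
Product: 17 schizolaenone C
Conditions: 3 M HCl, MeOH, 40 °C
Reagents that add atoms: none
Why: Acid-catalysed acetal methanolysis removes all four MOM groups under the mild conditions routinely used for prenylated and geranylated flavanones, which leave the olefins and the C2 configuration intact.

**Compound list**
1 | 5-fluororesorcinol (5-fluorobenzene-1,3-diol) | Oc1cc(F)cc(O)c1 | starting material
2 | 1-fluoro-3,5-bis(methoxymethoxy)benzene | COCOc1cc(F)cc(OCOC)c1 | intermediate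
3 | geranyl bromide, (2E)-1-bromo-3,7-dimethylocta-2,6-diene | CC(C)=CCC/C(C)=C/CBr | starting material
4 | [4-fluoro-2,6-bis(methoxymethoxy)phenyl]lithium | [Li]c1c(OCOC)cc(F)cc1OCOC | intermediate
5 | 5-fluoro-2-geranyl-1,3-bis(methoxymethoxy)benzene | CC(C)=CCC/C(C)=C/Cc1c(OCOC)cc(F)cc1OCOC | intermediate
6 | [6-fluoro-3-geranyl-2,4-bis(methoxymethoxy)phenyl]lithium | CC(C)=CCC/C(C)=C/Cc1c(OCOC)cc(F)c([Li])c1OCOC | intermediate
7 | [6-fluoro-3-geranyl-2,4-bis(methoxymethoxy)phenyl]magnesium bromide | CC(C)=CCC/C(C)=C/Cc1c(OCOC)cc(F)c([Mg]Br)c1OCOC | intermediate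
8 | 2-[6-fluoro-3-geranyl-2,4-bis(methoxymethoxy)phenyl]-1,3-dithiane | CC(C)=CCC/C(C)=C/Cc1c(OCOC)cc(F)c(c1OCOC)C1SCCCS1 | intermediate
9 | 3,5-dihydroxybenzaldehyde | O=Cc1cc(O)cc(O)c1 | starting material
10 | 3,5-bis(methoxymethoxy)benzaldehyde | O=Cc1cc(OCOC)cc(OCOC)c1 | intermediate
11 | rac-2-[3,5-bis(methoxymethoxy)phenyl]oxirane | C1OC1c1cc(OCOC)cc(OCOC)c1 | intermediate
12 | (2R)-2-[3,5-bis(methoxymethoxy)phenyl]oxirane | C1[C@@H](c2cc(OCOC)cc(OCOC)c2)O1 | intermediate
13 | 2-lithio-2-[6-fluoro-3-geranyl-2,4-bis(methoxymethoxy)phenyl]-1,3-dithiane | CC(C)=CCC/C(C)=C/Cc1c(OCOC)cc(F)c(c1OCOC)C1([Li])SCCCS1 | intermediate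
14 | lithium (1S)-1-[3,5-bis(methoxymethoxy)phenyl]-2-{2-[6-fluoro-3-geranyl-2,4-bis(methoxymethoxy)phenyl]-1,3-dithian-2-yl}ethanolate | CC(C)=CCC/C(C)=C/Cc1c(OCOC)cc(F)c(c1OCOC)C1(SCCCS1)C[C@@H](c1cc(OCOC)cc(OCOC)c1)O[Li] | intermediate
15 | (2S)-2-[3,5-bis(methoxymethoxy)phenyl]-6-geranyl-5,7-bis(methoxymethoxy)spiro[chromane-4,2'-[1,3]dithiane] | CC(C)=CCC/C(C)=C/Cc1c(OCOC)cc2c(c1OCOC)C1(SCCCS1)C[C@@H](c1cc(OCOC)cc(OCOC)c1)O2 | intermediate
16 | (2S)-2-[3,5-bis(methoxymethoxy)phenyl]-6-geranyl-5,7-bis(methoxymethoxy)chroman-4-one | CC(C)=CCC/C(C)=C/Cc1c(OCOC)cc2c(c1OCOC)C(=O)C[C@@H](c1cc(OCOC)cc(OCOC)c1)O2 | intermediate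
17 | schizolaenone C, (2S)-2-(3,5-dihydroxyphenyl)-6-geranyl-5,7-dihydroxychroman-4-one | CC(C)=CCC/C(C)=C/Cc1c(O)cc2c(c1O)C(=O)C[C@@H](c1cc(O)cc(O)c1)O2 | target

**Totals**
Total step count: 9. Longest linear sequence: 6 (steps 1, 2, 3, 7, 8, 9; the epoxide arm 4, 5, 6, 7, 8, 9 is equally long).

**Three steps most likely to fail**

Step 7 is the riskiest, because fluoride displacement from an arene that carries no conjugating acceptor may stall, and hot alkoxide could move the benzylic–allylic olefin of the geranyl group. The fallback sets out from alkoxide 14, which is quenched cold with NH4Cl instead of being heated, to give the open-chain alcohol (1S)-1-[3,5-bis(methoxymethoxy)phenyl]-2-{2-[6-fluoro-3-geranyl-2,4-bis(methoxymethoxy)phenyl]-1,3-dithian-2-yl}ethanol F1. The dithiane is then removed first (MeI, CaCO3, aqueous MeCN) to give the β-hydroxy ketone (3S)-3-[3,5-bis(methoxymethoxy)phenyl]-1-[6-fluoro-3-geranyl-2,4-bis(methoxymethoxy)phenyl]-3-hydroxypropan-1-one F2, in which the ortho carbonyl now activates the C–F bond. Ring closure by carbonyl-activated SNAr (Cs2CO3, MeCN, 0 °C, short contact to limit E1cB dehydration) comes back to the route at 16.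

Step 3 is next, because the hindered o-fluoroaryl Grignard reagent may couple poorly with 2-chloro-1,3-dithiane. The fallback sets out from 5: the same lithiation is quenched with DMF to give 6-fluoro-3-geranyl-2,4-bis(methoxymethoxy)benzaldehyde F3, which is thioacetalised under neutral conditions with 1,3-bis(trimethylsilylthio)propane and catalytic ZnI2 in Et2O, so the MOM groups are not exposed to protic or strong Lewis acid. It comes back to the route at 8.

Step 2 is third, because lithiation could go partly next to fluorine instead of between the two OMOM groups. The fallback avoids lithiation and sets out from 1: alumina-templated ortho,ortho-allylation of the free resorcinol with geraniol (acidic Al2O3, 1,2-dichloroethane, reflux) places the chain between the two hydroxyls and gives 5-fluoro-2-geranylbenzene-1,3-diol F4. Bis-MOM protection (NaH, MOMCl) then comes back to the route at 5.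

**Further compounds**
F1 | step 7 | (1S)-1-[3,5-bis(methoxymethoxy)phenyl]-2-{2-[6-fluoro-3-geranyl-2,4-bis(methoxymethoxy)phenyl]-1,3-dithian-2-yl}ethanol | CC(C)=CCC/C(C)=C/Cc1c(OCOC)cc(F)c(c1OCOC)C1(SCCCS1)C[C@@H](c1cc(OCOC)cc(OCOC)c1)O
F2 | step 7 | (3S)-3-[3,5-bis(methoxymethoxy)phenyl]-1-[6-fluoro-3-geranyl-2,4-bis(methoxymethoxy)phenyl]-3-hydroxypropan-1-one | CC(C)=CCC/C(C)=C/Cc1c(OCOC)cc(F)c(c1OCOC)C(=O)C[C@@H](c1cc(OCOC)cc(OCOC)c1)O
F3 | step 3 | 6-fluoro-3-geranyl-2,4-bis(methoxymethoxy)benzaldehyde | CC(C)=CCC/C(C)=C/Cc1c(OCOC)cc(F)c(C=O)c1OCOC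
F4 | step 2 | 5-fluoro-2-geranylbenzene-1,3-diol | CC(C)=CCC/C(C)=C/Cc1c(O)cc(F)cc1O
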